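Each turn of the round on the card takes one D and one L and gives one Z, so c_D + c_Z stayed at the D charged, apart from the little held on the catalyst. L is the limiting reagent in the three new flasks, with c_L below c_D, so I set their ceiling at 70.0% of the D charged.

| flask | D | L | Q | temperature | remark | time |
|---|---|---|---|---|---|---|
| maple | 0.12 M | 0.056 M | 3 mM | 30 °C | run made earlier |  |
| larch | 0.12 M | 0.13 M | 3 mM | 42 °C | run made earlier |  |
| teal | 0.12 M | 0.0840 M | 3.0 mM | 50 °C |  | 10 h |
| amber | 0.12 M | 0.0840 M | 3.0 mM | 35 °C |  | 10 h |
| green | 0.12 M | 0.0840 M | 3.0 mM |  | at 35 °C until 2.0 h, from then on at 50 °C | 10 h |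

- maple (time / h: Z / %): 2.50: 23.5; 5.00: 35.0; 10.0: 45.7; 15.0: 45.1
- larch (time / h: Z / %): 0.500: 10.5; 1.00: 22.0; 2.50: 40.6; 6.00: 65.9

(scatter of a reading: 1 percentage point)

- the flask with the highest amount of Z, in percent of the D charged ("all alike" if they lie within 1.5 percentage points) (teal / amber / green / all alike)
- final Z, as a percentage of the D charged, in teal
- final Z, as a percentage of the D charged, in amber
- final Z, as a percentage of the D charged, in green

- what may be going on: Q -> X; L + Q <-> G; E <-> J; J -> Q + Z; D + G -> E

I read the runs as a ladder of times. On the first rung the catalyst entered the round: larch gave 10.5% at 0.500 h and 22.0% at 1.00 h, with no visible lag.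

On the next rung the limiting reagent fell. I replaced the falling curve of the partner by its mean, which made the loss of the limiting reagent pseudo-first-order. Maple at 5.00 h gave 2.80 /M/h, and larch at 6.00 h gave 1.98 /M/h. These are readings of the pair constant κ: the logarithm of the fall of the limiting reagent, divided by the partner's mean concentration and by the time. The two runs differed in L as well as in temperature, so the fall of κ on heating was a doubtful reading. I still carried it on a log scale, to 2.42 /M/h at 35 °C and 1.57 /M/h at 50 °C.

Taking the mean c_D as if Z reached the ceiling, 0.0780 M, the mean life of L came to 5.29 h cool and 8.14 h hot, longer when hot. I reckoned Z as the ceiling times the share of L used: amber 59.4%, green 52.0%, teal 49.5%. I expected these to run low, since a Z below the ceiling leaves the mean c_D higher than the one I took.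

On the last rung I put the loss of catalyst. Maple's last reading, 45.1%, stood near its ceiling of 46.7%, so in maple the catalyst lasted while L fell, but no run shown was made at 50 °C.

The forecast gave 58% for teal, 61% for amber and 62% for green, with green narrowly on top in its words “Green gets its early conversion cool, then a modest boost”, whereas my reckoning put amber higher than the other two.

Teal gave 51.9%, amber 61.4% and green 54.0%, so amber led, each above my reckoning.

    Q → X (k = 8.35 × 10⁻⁵ /min, Ea = 112 kJ/mol)
    L + Q ⇌ G (K = 6.14 /M, k = 21.0 /M/min, Ea = 63.0 kJ/mol, ΔH = −78.0 kJ/mol)
    E ⇌ J (K = 0.640, k = 6.74 /min, Ea = 82.0 kJ/mol, ΔH = 45.0 kJ/mol)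
    J → Q + Z (k = 1.67 /min, Ea = 76.0 kJ/mol)
    D + G → E (k = 4.04 /M/min, Ea = 40.0 kJ/mol)
    (constants at 35 °C)

Amber held G at 12.0% of the catalyst at 5.00 h while D + G → E ran, and its end, with 12% of L and 39% of D left, gives κ = 2.55 /M/h. Green, after its change at 2.0 h, ran that step with G at 4.06% of the catalyst at 5.00 h, while X reached 25.6% of the catalyst by 10.0 h; green's hot stretch gives κ = 1.70 /M/h, lower than amber's. A neighbour of green with 0.021 M of L had a ceiling of 17.5%, my carried κ values reckoned 14.9% for it, and that flask gave 15.8%.

The runs were computed with made-up constants, noise included.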